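**Plan**

1. Numbering used throughout: C1 = quaternary ring-fusion carbon with Me, C2, C3, C4 = C(OH)(i-Pr), C5 = ring-fusion CH, C6 (ester O), C7 (OH), C8 (Me, epoxide), C9 (epoxide CH), C10 (CH2); β is the face of the C1 methyl, α the other.
2. Retrosynthesis: cut the aroyl C–O at C6, the epoxide O (to C8=C9), the C4–i-Pr bond (to a C4 ketone), the C6–O/C5–H pair (hydroboration of C5=C6) and the C7 carbinol (to a ketone, then a doubly allylic CH2). The resulting cyclohepta-1,4-diene is cut at C10–C9 and C7–C8 in one operation into a vinylcyclopropane and 1-(trimethylsilyl)propyne; the cyclopropane is cut to an acyclic diazo keto ester.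
3. Enabling feature: in the seven-membered ring the five carbons C7–C6–C5–C1–C10 end in a CH2 (C10) on the quaternary C1 and pass through the ring fusion. Bonding C10 to C5 makes them a bridgehead-vinyl bicyclo[3.1.0]hexane (cyclopropane C1–C5–C10 on the cyclopentane edge C1–C5), and the epoxide carbons C8(Me)–C9 are an alkyne, so a rhodium-catalysed [5+2] cycloaddition builds the ring.
4. Forward order: cyclopentane and cyclopropane together (intramolecular cyclopropanation), then the seven-membered ring ([5+2]), then C7 oxygen, C5-H/C6-OH, C4 carbinol, epoxide, ester, deprotection.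
5. Stereochemistry: C1 from a catalytic asymmetric cyclopropanation; C7 from a CBS reduction; C5 and C6 (one hydroboration), C4 (i-Pr addition) and C8/C9 (epoxidation) by substrate control from the C1 methyl and the C7 benzyloxy group.

Key step: step 8

Assumption: the (S,S)-bis(oxazoline) ligand in step 3 is taken to give the (1R,5R) bicycle; if the sense of induction is the reverse, the (R,R) ligand is used.

**Route**

Step 1
Reactants: 1 methyl acetoacetate; 2 3-chloro-2-methylprop-1-ene
Product: 4 methyl 6-methyl-3-oxohept-6-enoate, via acetoacetate dianion 3 (not isolated)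
Conditions: NaH, THF, 0 °C; n-BuLi, 0 °C; then 2, 0 °C to rt; dilute aq. HCl work-up
Reagents that add atoms: none
Why: Dianion γ-alkylation: the terminal carbanion is the more nucleophilic site and displaces the allylic chloride by SN2, no stereocenter being formed.

Step 2
Reactants: 4 methyl 6-methyl-3-oxohept-6-enoate
Product: 5 methyl 2-diazo-6-methyl-3-oxohept-6-enoate
Conditions: 4-acetamidobenzenesulfonyl azide, Et3N, MeCN, 0 °C to rt
Reagents that add atoms: 4-acetamidobenzenesulfonyl azide, CC(=O)Nc1ccc(cc1)S(=O)(=O)N=[N+]=[N-]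
Why: Regitz diazo transfer to the doubly activated methylene of a β-keto ester is a standard, high-yielding reaction.

Step 3
Reactants: 5 methyl 2-diazo-6-methyl-3-oxohept-6-enoate
Product: 6 methyl (1R,5R)-5-methyl-2-oxobicyclo[3.1.0]hexane-1-carboxylate
Conditions: CuOTf·0.5C6H6 (5 mol %), 2,2'-(propane-2,2-diyl)bis[(4S)-4-tert-butyl-4,5-dihydrooxazole] (6 mol %), toluene, 50 °C, slow addition of 5
Reagents that add atoms: none
Why: Asymmetric intramolecular cyclopropanation: the monovalent copper carbene adds to the tethered 1,1-disubstituted alkene, the tether enforces the cis-fused bicycle, and the chiral ligand selects the alkene face and so fixes the quaternary C1 (and C5).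

Step 4
Reactants: 6 methyl (1R,5R)-5-methyl-2-oxobicyclo[3.1.0]hexane-1-carboxylate
Product: 7 methyl (1R,5R)-5-methylspiro[bicyclo[3.1.0]hexane-2,2'-[1,3]dioxolane]-1-carboxylate
Conditions: 1,2-bis(trimethylsilyloxy)ethane, Me3SiOTf (cat.), CH2Cl2, −78 to −20 °C
Reagents that add atoms: 1,2-bis(trimethylsilyloxy)ethane, C[Si](C)(C)OCCO[Si](C)(C)C
Why: Silyl-transfer ketalisation protects the hindered C4 ketone at low temperature, where the doubly activated cyclopropane should not open; the symmetric dioxolane adds no stereocenter.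

Step 5
Reactants: 7 methyl (1R,5R)-5-methylspiro[bicyclo[3.1.0]hexane-2,2'-[1,3]dioxolane]-1-carboxylate
Product: 8 [(1S,5R)-5-methylspiro[bicyclo[3.1.0]hexane-2,2'-[1,3]dioxolan]-1-yl]methanol
Conditions: LiAlH4, THF, 0 °C
Reagents that add atoms: none
Why: Hydride reduction of the ester to the primary alcohol; the ketal and the now unactivated cyclopropane are inert.

Step 6
Reactants: 8 [(1S,5R)-5-methylspiro[bicyclo[3.1.0]hexane-2,2'-[1,3]dioxolan]-1-yl]methanol
Product: 9 (1S,5R)-5-methylspiro[bicyclo[3.1.0]hexane-2,2'-[1,3]dioxolane]-1-carbaldehyde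
Conditions: (n-Pr4N)RuO4 (5 mol %), N-methylmorpholine N-oxide, 4 Å molecular sieves, CH2Cl2, rt
Reagents that add atoms: none
Why: Ley–Griffith oxidation under neutral conditions converts the neopentyl-type primary alcohol into the non-enolisable aldehyde without touching the ketal.

Step 7
Reactants: 9 (1S,5R)-5-methylspiro[bicyclo[3.1.0]hexane-2,2'-[1,3]dioxolane]-1-carbaldehyde
Product: 10 (1R,5R)-1-ethenyl-5-methylspiro[bicyclo[3.1.0]hexane-2,2'-[1,3]dioxolane]
Conditions: Ph3PCH3Br, KOt-Bu, THF, 0 °C to rt
Reagents that add atoms: methyltriphenylphosphonium bromide, C[P+](c1ccccc1)(c1ccccc1)c1ccccc1.[Br-]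
Why: Wittig methylenation of the hindered, non-enolisable aldehyde installs the vinyl group (C6=C7) on the bridgehead carbon C5.

Step 8
Reactants: 10 (1R,5R)-1-ethenyl-5-methylspiro[bicyclo[3.1.0]hexane-2,2'-[1,3]dioxolane]; 11 1-(trimethylsilyl)propyne
Product: 12 4,4-(ethylenedioxy)-9-(trimethylsilyl)-11,12,13-trinordauca-5,8-diene (1-methyl-8-methyl-9-SiMe3 bicyclo[5.3.0]deca-5,8-diene with the C4 dioxolane, C1 R-configured)
Conditions: [Rh(CO)2Cl]2 (5 mol %), 11 (3 equiv), ClCH2CH2Cl, 80 °C
Reagents that add atoms: none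
Why: Monovalent rhodium binds the vinyl group of 10 and inserts into the C5–C10 cyclopropane bond to give a σ-alkyl/π-allyl trivalent rhodacycle (C10–Rh, allyl C5–C6–C7); the alkyne inserts at the allyl terminus C7 (new C7–C8 bond) and C(sp2)–C(sp3) reductive elimination joins C9 to C10. The closest known reaction type is the rhodium-catalysed intermolecular [5+2] cycloaddition of 1-substituted vinylcyclopropanes with alkynes. The seven-membered ring is closed by this reductive elimination from an eight-membered rhodacycle, that is as a formal two-carbon ring expansion of the cyclopropane across the cyclopentane edge C1–C5, not by an exo or endo attack. No new stereocenter is formed: C5 becomes sp2 and the quaternary C1 keeps its configuration because none of its bonds is broken. Two selectivities are needed: cleavage of C5–C10 and not of C5–C1, secured because insertion into the bond to the CH2 gives a primary alkyl–rhodium whereas the other would give a tertiary one at C1 (the quaternary C1 also leaves the rhodacycle without β-hydrogens); and the alkyne orientation, secured by the bulk of SiMe3, which should stay on the rhodium-bound carbon away from the C–C bond formed in the insertion and so end on C9 next to C10. The silyl group then shields C8=C9 in the hydroboration and is removed by protodesilylation.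

Step 9
Reactants: 12 4,4-(ethylenedioxy)-9-(trimethylsilyl)-11,12,13-trinordauca-5,8-diene
Product: 13 4,4-(ethylenedioxy)-9-(trimethylsilyl)-11,12,13-trinordauca-5,8-dien-7-one
Conditions: CrO3, 3,5-dimethylpyrazole, CH2Cl2, −20 °C
Reagents that add atoms: chromium trioxide, O=[Cr](=O)=O
Why: Allylic oxidation: the doubly allylic C7 methylene is the weakest C–H position and both termini of the derived pentadienyl system (C5, C9) are fully substituted, so the hexavalent chromium–pyrazole reagent should oxidise C7 to the cross-conjugated dienone.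

Step 10
Reactants: 13 4,4-(ethylenedioxy)-9-(trimethylsilyl)-11,12,13-trinordauca-5,8-dien-7-one
Product: 14 4,4-(ethylenedioxy)-9-(trimethylsilyl)-11,12,13-trinordauca-5,8-dien-7β-ol (C7 S)
Conditions: (R)-2-methyl-CBS-oxazaborolidine (0.3 equiv), catecholborane, toluene, −78 °C
Reagents that add atoms: none
Why: Corey–Bakshi–Shibata reduction delivers hydride 1,2 under reagent control; with the α-methyl-β-silyl alkenyl arm (C8) as the large group and the C6H= arm as the small one, the (R)-catalyst should give the 7β (S) alcohol.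

Step 11
Reactants: 14 4,4-(ethylenedioxy)-9-(trimethylsilyl)-11,12,13-trinordauca-5,8-dien-7β-ol
Product: 15 7β-benzyloxy-4,4-(ethylenedioxy)-9-(trimethylsilyl)-11,12,13-trinordauca-5,8-diene
Conditions: NaH, BnBr, DMF, 0 °C to rt
Reagents that add atoms: benzyl bromide, BrCc1ccccc1
Why: Williamson etherification under basic conditions protects the acid-sensitive doubly allylic alcohol with retention at C7 and gives the group that steers the next step.

Step 12
Reactants: 15 7β-benzyloxy-4,4-(ethylenedioxy)-9-(trimethylsilyl)-11,12,13-trinordauca-5,8-diene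
Product: 17 7β-benzyloxy-4,4-(ethylenedioxy)-9-(trimethylsilyl)-11,12,13-trinordauc-8-en-6α-ol (5α-H), via C6 alkylborane 16 (not isolated)
Conditions: BH3·SMe2, THF, 0 °C to rt; then NaOH, H2O2, 0 °C
Reagents that add atoms: borane–dimethyl sulfide, [BH3-][S+](C)C (boron only in 16); hydrogen peroxide, OO
Why: Hydroboration–oxidation: syn addition to the trisubstituted C5=C6 alkene from the α face, opposite the C1 methyl and the C7 benzyloxy group, puts boron on C6 and hydrogen on C5 in one event, and oxidation with retention gives the 6α-alcohol and the trans ring fusion, while the tetrasubstituted vinylsilane should not react.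

Step 13
Reactants: 17 7β-benzyloxy-4,4-(ethylenedioxy)-9-(trimethylsilyl)-11,12,13-trinordauc-8-en-6α-ol
Product: 19 7β-benzyloxy-6α-hydroxy-11,12,13-trinordauc-8-en-4-one (5α-H), via keto vinylsilane 18 (not isolated)
Conditions: CF3CO2H, CH2Cl2/H2O, 0 °C to rt; NaHCO3/MeOH work-up
Reagents that add atoms: water, O
Why: Ketal hydrolysis and protodesilylation: aqueous acid unmasks the C4 ketone, and ipso-protonation of the vinylsilane at C9 gives a tertiary β-silyl cation at C8 that loses silicon, leaving the C8=C9 alkene where it was.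

Step 14
Reactants: 19 7β-benzyloxy-6α-hydroxy-11,12,13-trinordauc-8-en-4-one
Product: 20 7β-benzyloxydauc-8-ene-4β,6α-diol
Conditions: i-PrMgCl (4 equiv), CeCl3 (4 equiv), THF, −78 to 0 °C
Reagents that add atoms: isopropylmagnesium chloride, CC(C)[Mg]Cl
Why: Organocerium 1,2-addition: the weakly basic reagent adds to the hindered, enolisable C4 ketone from the α face, anti to the axial C1 methyl, which should give the 4β-hydroxy-4α-isopropyl carbinol.

Step 15
Reactants: 20 7β-benzyloxydauc-8-ene-4β,6α-diol
Product: 21 7β-benzyloxy-8α,9α-epoxydaucane-4β,6α-diol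
Conditions: m-CPBA, NaHCO3, CH2Cl2, 0 °C
Reagents that add atoms: 3-chloroperoxybenzoic acid, OOC(=O)c1cccc(Cl)c1
Why: Prilezhaev epoxidation of the only alkene should occur on the α face, which carries the homoallylic 6α-hydroxyl, because the β face is screened by the 7β-benzyloxy group and the C1 methyl; the buffer guards against transannular opening by the 4β-hydroxyl.

Step 16
Reactants: 21 7β-benzyloxy-8α,9α-epoxydaucane-4β,6α-diol; 22 4-(benzyloxy)benzoyl chloride
Product: 23 7β-benzyloxy-8α,9α-epoxy-4β-hydroxydaucan-6α-yl 4-(benzyloxy)benzoate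
Conditions: Et3N, DMAP (cat.), CH2Cl2, 0 °C to rt
Reagents that add atoms: none
Why: DMAP-catalysed acylation takes the secondary 6α-hydroxyl; the tertiary C4 hydroxyl is too hindered to react and the basic medium spares the epoxide.

Step 17
Reactants: 23 7β-benzyloxy-8α,9α-epoxy-4β-hydroxydaucan-6α-yl 4-(benzyloxy)benzoate
Product: 24 8α,9α-epoxy-4β,7β-dihydroxydaucan-6α-yl 4-hydroxybenzoate (CNP0290052.1)
Conditions: H2 (1 atm), Pd/C, EtOAc, rt
Reagents that add atoms: none
Why: Hydrogenolysis cleaves both benzyl ethers under neutral conditions, which should leave the benzoate ester in place without acyl migration and the trialkyl epoxide intact.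

**Compound list**

1 | methyl acetoacetate | COC(=O)CC(C)=O | starting material
2 | 3-chloro-2-methylprop-1-ene | ClCC(C)=C | starting material
3 | methyl acetoacetate dianion (sodium lithium salt) | COC(=O)[CH-]C(=O)[CH2-].[Na+].[Li+] | intermediate (not isolated)
4 | methyl 6-methyl-3-oxohept-6-enoate | COC(=O)CC(=O)CCC(C)=C | intermediate
5 | methyl 2-diazo-6-methyl-3-oxohept-6-enoate | COC(=O)C(=[N+]=[N-])C(=O)CCC(C)=C | intermediate
6 | methyl (1R,5R)-5-methyl-2-oxobicyclo[3.1.0]hexane-1-carboxylate | O=C1CC[C@]2(C)C[C@]12C(=O)OC | intermediate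
7 | methyl (1R,5R)-5-methylspiro[bicyclo[3.1.0]hexane-2,2'-[1,3]dioxolane]-1-carboxylate | O1CCOC12CC[C@]3(C)C[C@]23C(=O)OC | intermediate
8 | [(1S,5R)-5-methylspiro[bicyclo[3.1.0]hexane-2,2'-[1,3]dioxolan]-1-yl]methanol | O1CCOC12CC[C@]3(C)C[C@]23CO | intermediate
9 | (1S,5R)-5-methylspiro[bicyclo[3.1.0]hexane-2,2'-[1,3]dioxolane]-1-carbaldehyde | O1CCOC12CC[C@]3(C)C[C@]23C=O | intermediate
10 | (1R,5R)-1-ethenyl-5-methylspiro[bicyclo[3.1.0]hexane-2,2'-[1,3]dioxolane] | O1CCOC12CC[C@]3(C)C[C@]23C=C | intermediate
11 | 1-(trimethylsilyl)propyne | CC#C[Si](C)(C)C | starting material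
12 | 4,4-(ethylenedioxy)-9-(trimethylsilyl)-11,12,13-trinordauca-5,8-diene | C[C@]12CCC3(OCCO3)C1=CCC(C)=C([Si](C)(C)C)C2 | intermediate
13 | 4,4-(ethylenedioxy)-9-(trimethylsilyl)-11,12,13-trinordauca-5,8-dien-7-one | C[C@]12CCC3(OCCO3)C1=CC(=O)C(C)=C([Si](C)(C)C)C2 | intermediate
14 | 4,4-(ethylenedioxy)-9-(trimethylsilyl)-11,12,13-trinordauca-5,8-dien-7β-ol | C[C@]12CCC3(OCCO3)C1=C[C@H](O)C(C)=C([Si](C)(C)C)C2 | intermediate
15 | 7β-benzyloxy-4,4-(ethylenedioxy)-9-(trimethylsilyl)-11,12,13-trinordauca-5,8-diene | C[C@]12CCC3(OCCO3)C1=C[C@H](OCc4ccccc4)C(C)=C([Si](C)(C)C)C2 | intermediate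
16 | 6α-boryl-7β-benzyloxy-4,4-(ethylenedioxy)-9-(trimethylsilyl)-11,12,13-trinordauc-8-ene (5α-H) | O1CCOC13CC[C@]2(C)CC([Si](C)(C)C)=C(C)[C@@H](OCc4ccccc4)[C@H](B)[C@H]23 | intermediate (not isolated)
17 | 7β-benzyloxy-4,4-(ethylenedioxy)-9-(trimethylsilyl)-11,12,13-trinordauc-8-en-6α-ol (5α-H) | O1CCOC13CC[C@]2(C)CC([Si](C)(C)C)=C(C)[C@@H](OCc4ccccc4)[C@H](O)[C@H]23 | intermediate
18 | 7β-benzyloxy-6α-hydroxy-9-(trimethylsilyl)-11,12,13-trinordauc-8-en-4-one (5α-H) | O=C1CC[C@]2(C)CC([Si](C)(C)C)=C(C)[C@@H](OCc3ccccc3)[C@H](O)[C@H]21 | intermediate (not isolated)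
19 | 7β-benzyloxy-6α-hydroxy-11,12,13-trinordauc-8-en-4-one (5α-H) | O=C1CC[C@]2(C)CC=C(C)[C@@H](OCc3ccccc3)[C@H](O)[C@H]21 | intermediate
20 | 7β-benzyloxydauc-8-ene-4β,6α-diol | CC(C)[C@]1(O)CC[C@]2(C)CC=C(C)[C@@H](OCc3ccccc3)[C@H](O)[C@H]21 | intermediate
21 | 7β-benzyloxy-8α,9α-epoxydaucane-4β,6α-diol | CC(C)[C@]1(O)CC[C@]2(C)C[C@@H]3O[C@]3(C)[C@@H](OCc3ccccc3)[C@H](O)[C@H]21 | intermediate
22 | 4-(benzyloxy)benzoyl chloride | O=C(Cl)c1ccc(OCc2ccccc2)cc1 | starting material
23 | 7β-benzyloxy-8α,9α-epoxy-4β-hydroxydaucan-6α-yl 4-(benzyloxy)benzoate | CC(C)[C@]1(O)CC[C@]2(C)C[C@@H]3O[C@]3(C)[C@@H](OCc3ccccc3)[C@H](OC(=O)c3ccc(OCc4ccccc4)cc3)[C@H]21 | intermediate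
24 | 8α,9α-epoxy-4β,7β-dihydroxydaucan-6α-yl 4-hydroxybenzoate (CNP0290052.1) | CC(C)[C@]1(O)CC[C@]2(C)C[C@@H]3O[C@]3(C)[C@@H](O)[C@H](OC(=O)c3ccc(O)cc3)[C@H]21 | target

**Step count and risks**

Total step count: 17. Longest linear sequence: 17 steps (1 and 2 to 24); 11 and 22 are bought.

Steps most likely to fail:

1. Step 8. Rhodium may insert into the internal C1–C5 cyclopropane bond, the hindered silyl alkyne may insert slowly or in the opposite orientation, or the vinylcyclopropane may isomerise instead of cycloadding. The fallback builds the ring stepwise, sets out from 6 and comes back at 19.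
   - Homoconjugate addition of a vinyl cuprate (vinylmagnesium bromide, CuBr·SMe2, THF, −40 °C) to the doubly activated cyclopropane of 6 at its CH2 carbon should give methyl 2-allyl-2-methyl-5-oxocyclopentane-1-carboxylate F1 (ester trans to allyl, C1 unchanged).
   - Ketalisation with ethylene glycol and TsOH should give the dioxolane ester F2.
   - Reduction with i-Bu2AlH at −78 °C should give the aldehyde F3.
   - γ-Alkoxyallylboration with B-[(Z)-3-(benzyloxy)-2-methylallyl]diisopinocampheylborane (from benzyl 2-methylallyl ether, s-BuLi and B-methoxydiisopinocampheylborane, in the enantiomeric form matched to the 6α-hydroxy-7β-benzyloxy configuration) should give the syn hydroxy ether F4.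
   - Ring-closing metathesis with second-generation Grubbs catalyst (H2IMes)(PCy3)Cl2Ru=CHPh should close C8=C9 to the bicyclic ketal alcohol F5.
   - Hydrolysis with PPTS in wet acetone returns 19.

2. Step 10. The two alkenyl arms of the dienone may be discriminated poorly by the catalyst, or the ring may impose an opposing facial bias. The fallback sets out from 13 and comes back at 14. Luche reduction (NaBH4, CeCl3·7H2O, MeOH, −78 °C) should give 14 together with its C7 epimer, 4,4-(ethylenedioxy)-9-(trimethylsilyl)-11,12,13-trinordauca-5,8-dien-7α-ol F6. The diastereomers are separated by chromatography, and F6 is oxidised back to 13 with MnO2 and recycled.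

3. Step 14. The hindered β-hydroxy ketone may enolise, be reduced by β-hydride transfer from the isopropyl reagent, or cleave by retro-aldol reaction. The fallback sets out from 19 and comes back at 20. Isopropenylmagnesium bromide with CeCl3 (a nucleophile without β-hydrogens and with less bulk) should give 7β-benzyloxy-dauca-8,11-diene-4β,6α-diol F7. Hydrogenation of its 1,1-disubstituted alkene with H2 and RhCl(PPh3)3 in benzene, which leaves the trisubstituted ring alkene and the benzyl ether, gives 20.

Further compounds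

F1 | step 8 | methyl 2-allyl-2-methyl-5-oxocyclopentane-1-carboxylate (ester trans to allyl) | O=C1CC[C@](C)(CC=C)[C@H]1C(=O)OC
F2 | step 8 | ethylene ketal of F1 | O1CCOC12CC[C@](C)(CC=C)[C@H]2C(=O)OC
F3 | step 8 | 2-allyl-2-methyl-5,5-(ethylenedioxy)cyclopentane-1-carbaldehyde | O1CCOC12CC[C@](C)(CC=C)[C@H]2C=O
F4 | step 8 | syn 1-[2-allyl-5,5-(ethylenedioxy)-2-methylcyclopentyl]-2-(benzyloxy)-3-methylbut-3-en-1-ol | O1CCOC12CC[C@](C)(CC=C)[C@H]2[C@@H](O)[C@H](OCc1ccccc1)C(C)=C
F5 | step 8 | 7β-benzyloxy-4,4-(ethylenedioxy)-11,12,13-trinordauc-8-en-6α-ol (5α-H) | O1CCOC13CC[C@]2(C)CC=C(C)[C@@H](OCc4ccccc4)[C@H](O)[C@H]23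
F6 | step 10 | 4,4-(ethylenedioxy)-9-(trimethylsilyl)-11,12,13-trinordauca-5,8-dien-7α-ol | C[C@]12CCC3(OCCO3)C1=C[C@@H](O)C(C)=C([Si](C)(C)C)C2
F7 | step 14 | 7β-benzyloxydauca-8,11-diene-4β,6α-diol | CC(=C)[C@]1(O)CC[C@]2(C)CC=C(C)[C@@H](OCc3ccccc3)[C@H](O)[C@H]21
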